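**Plan**

1. Retrosynthesis: the furanone ring bond O1–C5 is cut first, so that C5 and the CH2OH carbon C6 become an oxirane and O1–C2 a tert-butyl ester. Then the C3–acyl bond is cut (C-acylation of a β-keto ester), then C3–C4 (crossed Claisen on a glycidate), and last C12–C13 of the fatty chain (copper-catalysed alkyl–alkyl coupling).
2. Forward: chain coupling and acid chloride; glycidate Claisen; C-acylation to an open-chain tricarbonyl. The only ring of the target arises in the last step, and no protecting group is used.
3. Enabling feature: C5 is α to the C4 carbonyl and vicinal to the oxygen on C6, so C5–C6 can be carried as an oxirane. The ester carbonyl oxygen at C2 lies 1,5 to C5. The acyl C=O and C4=O flanking C3 form a 1,3-diketone that takes up a temporary six-membered difluoroboron chelate ring, which masks both ketone oxygens and holds the ester beside C5.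
4. Stereochemistry: C5 (S) comes from methyl (R)-glycidate by SN2 inversion in the ring closure. C14 (S) of the chain comes from (S)-1-bromo-2-methylbutane.

Key step: step 5

Remark: compounds 12 and 15 are drawn as single enol tautomers; both are rapidly equilibrating tautomer mixtures, and the tautomer drawn has no bearing on the route.

**Route**

Step 1
Reactants: 1 (S)-1-bromo-2-methylbutane; 2 12-bromododecanoic acid
Product: 5 (S)-14-methylhexadecanoic acid, via (S)-2-methylbutylmagnesium bromide 3 (not isolated), via chloromagnesium 12-bromododecanoate 4 (not isolated)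
Conditions: 1, Mg, THF, 40 °C; separately 2, MeMgCl (1.0 equiv), THF, −20 °C; then 3 (1.3 equiv), Li2CuCl4 (3 mol%), −20 °C → rt; aq. HCl
Reagents that add atoms: none
Why: Kochi-type Li2CuCl4-catalysed sp3–sp3 cross-coupling of a primary alkyl Grignard reagent with the primary bromide of an ω-bromo carboxylate salt should join the chain, and the stereocenter, β to magnesium, is not touched.

Step 2
Reactants: 5 (S)-14-methylhexadecanoic acid
Product: 6 (S)-14-methylhexadecanoyl chloride
Conditions: (COCl)2 (1.3 equiv), DMF (cat.), CH2Cl2, 0 °C → rt; evaporated and used crude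
Reagents that add atoms: oxalyl chloride, O=C(Cl)C(=O)Cl
Why: Vilsmeier-type acid chloride formation with only volatile by-products should be clean for a saturated fatty acid.

Step 3
Reactants: 7 methyl (R)-oxirane-2-carboxylate (methyl (R)-glycidate); 8 tert-butyl acetate
Product: 10 tert-butyl 3-[(2R)-oxiran-2-yl]-3-oxopropanoate, via lithium enolate of tert-butyl acetate 9 (not isolated)
Conditions: 8 (2.2 equiv), LiN(iPr)2 (2.2 equiv), THF, −78 °C; then 7, −78 °C, 1 h; AcOH, −78 °C
Reagents that add atoms: none
Why: In this crossed Claisen condensation the glycidate ester carbonyl should be attacked far faster than the oxirane at −78 °C, the product is protected as its enolate, and the oxirane C–H cannot enolise, so the (R) configuration is retained.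

Step 4
Reactants: 10 tert-butyl 3-[(2R)-oxiran-2-yl]-3-oxopropanoate; 6 (S)-14-methylhexadecanoyl chloride
Product: 12 tert-butyl (16S)-16-methyl-2-[(2R)-oxirane-2-carbonyl]-3-oxooctadecanoate (chelated enol form), via chloromagnesium epoxy keto ester enolate 11 (not isolated)
Conditions: 10, MgCl2 (1.1 equiv), pyridine (2.0 equiv), CH2Cl2, 0 °C, 20 min; then 6 (1.0 equiv), 0 °C, 2 h; cold aq. citric acid; used crude
Reagents that add atoms: none
Why: Rathke soft-enolisation C-acylation of a β-keto ester (MgCl2, amine base, acid chloride) should give the C-acylated tricarbonyl through the chelated magnesium enolate, since the oxirane is a far weaker electrophile than the acid chloride at 0 °C and neither stereocenter is involved.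

Step 5
Reactants: 12 tert-butyl (16S)-16-methyl-2-[(2R)-oxirane-2-carbonyl]-3-oxooctadecanoate
Product: 15 (5S)-4-hydroxy-5-(hydroxymethyl)-3-[(14S)-14-methylhexadecanoyl]furan-2(5H)-one, via difluoroboron diketonate chelate of the tricarbonyl 13 (not isolated), via difluoroboron chelate of the acyl tetronic acid 14 (not isolated)
Conditions: BF3·OEt2 (2.5 equiv), CH2Cl2, −40 → 0 °C; then MeOH, 65 °C
Reagents that add atoms: none
Why: Proposed new method: BF3·OEt2 should first turn the enolised 1,3-diketone of 12 (acyl C=O and C4=O) into the six-membered difluoroboron chelate 13, which ties up both ketone oxygens and holds the tert-butyl ester on C3 syn to the oxirane on C4; a second BF3 then activates the oxirane, the ester carbonyl oxygen opens it at C5 from the rear, the 2-tert-butoxy oxocarbenium ion sheds 2-methylpropene to give the chelated lactone 14, and methanolysis frees 15 from boron. The closest known reaction types are the acid-promoted epoxide-opening lactonisation of tert-butyl γ,δ-epoxy esters with loss of 2-methylpropene, the cyclisation of 4-halo-3-oxobutanoates to tetronic acids, and the formation and methanolysis of BF2 chelates of 3-acyl tetronic and tetramic acids; what is new is an oxirane α to the ketone serving as the electrophile on a 2-acyl-3-oxo ester. The furanone ring closes in the 5-exo-tet mode (the breaking C5–O bond of the oxirane lies outside the new ring), and the temporary dioxaborinine ring closes by simple O–B chelation. The new stereocenter C5 is controlled by the (R)-oxirane carbon: the C4 carbonyl-type carbon disfavours cationic character at C5, so the opening should be SN2 with inversion and give (5S), while C6 is released as the free CH2OH. The step needs the ester oxygen to win over the acyl ketone oxygen (which would close a 3(2H)-furanone) and C5 to win over C6 (6-endo); the chelate ring takes the ketone oxygens out of play, and the exo geometry together with SN2 activation next to C4 favours C5. Fluoride transfer to the oxirane is the remaining competitor and should be held back by the low temperature and the intramolecular nucleophile.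

**Compound list**

1 | (S)-1-bromo-2-methylbutane | CC[C@H](C)CBr | starting material
2 | 12-bromododecanoic acid | OC(=O)CCCCCCCCCCCBr | starting material
3 | (S)-2-methylbutylmagnesium bromide | CC[C@H](C)C[Mg]Br | intermediate
4 | chloromagnesium 12-bromododecanoate | BrCCCCCCCCCCCC(=O)O[Mg]Cl | intermediate
5 | (S)-14-methylhexadecanoic acid | CC[C@H](C)CCCCCCCCCCCCC(=O)O | intermediate
6 | (S)-14-methylhexadecanoyl chloride | CC[C@H](C)CCCCCCCCCCCCC(=O)Cl | intermediate
7 | methyl (R)-oxirane-2-carboxylate | COC(=O)[C@H]1CO1 | starting material
8 | tert-butyl acetate | CC(=O)OC(C)(C)C | starting material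
9 | lithium enolate of tert-butyl acetate | [Li]OC(=C)OC(C)(C)C | intermediate
10 | tert-butyl 3-[(2R)-oxiran-2-yl]-3-oxopropanoate | CC(C)(C)OC(=O)CC(=O)[C@H]1CO1 | intermediate
11 | chloromagnesium enolate of tert-butyl 3-[(2R)-oxiran-2-yl]-3-oxopropanoate | CC(C)(C)OC(=O)C=C(O[Mg]Cl)[C@H]1CO1 | intermediate
12 | tert-butyl (16S)-16-methyl-2-[(2R)-oxirane-2-carbonyl]-3-oxooctadecanoate (chelated enol drawn) | CC[C@H](C)CCCCCCCCCCCC/C(O)=C(\C(=O)OC(C)(C)C)C(=O)[C@H]1CO1 | intermediate
13 | difluoroboron 1,3-diketonate chelate of 12 | CC[C@H](C)CCCCCCCCCCCCC1=[O+][B-](F)(F)OC([C@H]2CO2)=C1C(=O)OC(C)(C)C | intermediate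
14 | difluoroboron chelate of 15 (acyl oxygen and 4-oxygen on boron) | CC[C@H](C)CCCCCCCCCCCCC1=[O+][B-](F)(F)OC2=C1C(=O)O[C@H]2CO | intermediate
15 | (5S)-4-hydroxy-5-(hydroxymethyl)-3-[(14S)-14-methylhexadecanoyl]furan-2(5H)-one | CC[C@H](C)CCCCCCCCCCCCC(=O)C1=C(O)[C@H](CO)OC1=O | target

**Step count and risks**

Total step count: 5. Longest linear sequence: 4 steps (steps 1, 2, 4, 5 from compound 1); the glycidate branch is 3 steps (steps 3, 4, 5).

Steps most likely to fail:

1. Step 5 (proposed new method). What may go wrong: ring closure through the acyl ketone oxygen instead of the ester oxygen if chelation is incomplete, 6-endo opening at C6, or fluoride delivery to the activated oxirane. Fallback with known chemistry, setting out from 6 and coming back at 15; here the ring is closed at C3–C4 and C5 is taken with retention from an (S)-glycerate.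
   - Compound 6 is added to Meldrum's acid and pyridine in CH2Cl2 at 0 °C to give 5-[(14S)-1-hydroxy-14-methylhexadecylidene]-2,2-dimethyl-1,3-dioxane-4,6-dione F1.
   - Commercial methyl (S)-2,3-dihydroxypropanoate is tritylated at the primary hydroxyl (Ph3CCl, Et3N, DMAP cat., CH2Cl2) to methyl (S)-2-hydroxy-3-(trityloxy)propanoate F2.
   - Heating F1 with F2 in toluene at 90 °C should trap the acylketene as methyl (2S)-2-{[(16S)-16-methyl-3-oxooctadecanoyl]oxy}-3-(trityloxy)propanoate F3.
   - Bu4NF in THF at rt should effect Lacey–Dieckmann cyclisation to (5S)-4-hydroxy-3-[(14S)-14-methylhexadecanoyl]-5-[(trityloxy)methyl]furan-2(5H)-one F4.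
   - TFA/H2O in CH2Cl2 at 0 °C removes the trityl group to give 15.

2. Step 4. What may go wrong: chloride- or magnesium-assisted opening of the keto-oxirane, competing O-acylation, or premature cyclisation of the tricarbonyl on work-up. Fallback setting out from 6 and 10 and coming back at 12; it replaces Lewis-acid soft enolisation with acyl transfer from a neutral acyl azole to a preformed enolate, free of chloride and magnesium.
   - Compound 6 is treated with 1H-benzotriazole and Et3N in CH2Cl2 to give 1-[(14S)-14-methylhexadecanoyl]-1H-benzotriazole F5.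
   - Compound 10 is deprotonated with NaH in THF at 0 °C to the sodium enolate of tert-butyl 3-[(2R)-oxiran-2-yl]-3-oxopropanoate F6.
   - F6 is C-acylated by F5 (0 °C → rt) and should give 12 after cold citric acid work-up.

3. Step 3. What may go wrong: attack of the ester enolate on the oxirane, oligomerisation of the glycidate, or loss of the small product on isolation. Fallback setting out from 7 and coming back at 10; it uses a Weinreb ketone synthesis in place of the Claisen condensation.
   - Compound 7 is saponified with KOH in EtOH at 0 °C to potassium (R)-oxirane-2-carboxylate F7, collected as the salt.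
   - Coupling of F7 with MeNH(OMe)·HCl and EDC·HCl in CH2Cl2 at 0 °C should give (R)-N-methoxy-N-methyloxirane-2-carboxamide F8.
   - Addition of 9 (1.5 equiv) to F8 in THF at −78 °C, then AcOH quench, should give 10 through the stable chelated tetrahedral adduct.

**Further compounds**

F1 | step 5 | 5-[(14S)-1-hydroxy-14-methylhexadecylidene]-2,2-dimethyl-1,3-dioxane-4,6-dione | CC[C@H](C)CCCCCCCCCCCCC(O)=C1C(=O)OC(C)(C)OC1=O
F2 | step 5 | methyl (S)-2-hydroxy-3-(trityloxy)propanoate | COC(=O)[C@@H](O)COC(c1ccccc1)(c1ccccc1)c1ccccc1
F3 | step 5 | methyl (2S)-2-{[(16S)-16-methyl-3-oxooctadecanoyl]oxy}-3-(trityloxy)propanoate | CC[C@H](C)CCCCCCCCCCCCC(=O)CC(=O)O[C@@H](COC(c1ccccc1)(c1ccccc1)c1ccccc1)C(=O)OC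
F4 | step 5 | (5S)-4-hydroxy-3-[(14S)-14-methylhexadecanoyl]-5-[(trityloxy)methyl]furan-2(5H)-one | CC[C@H](C)CCCCCCCCCCCCC(=O)C1=C(O)[C@H](COC(c2ccccc2)(c2ccccc2)c2ccccc2)OC1=O
F5 | step 4 | 1-[(14S)-14-methylhexadecanoyl]-1H-benzotriazole | CC[C@H](C)CCCCCCCCCCCCC(=O)n1nnc2ccccc12
F6 | step 4 | sodium enolate of tert-butyl 3-[(2R)-oxiran-2-yl]-3-oxopropanoate | [Na+].CC(C)(C)OC(=O)C=C([O-])[C@H]1CO1
F7 | step 3 | potassium (R)-oxirane-2-carboxylate | [K+].[O-]C(=O)[C@H]1CO1
F8 | step 3 | (R)-N-methoxy-N-methyloxirane-2-carboxamide | CON(C)C(=O)[C@H]1CO1
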